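A ratio of two mean partner levels is what I would carry from flask to flask here, so let it be examined.

in all of them: solid substrate 0.40 M

| charge | partner | remark | time |
|---|---|---|---|
| Wednesday's | 2.1 equiv | run made earlier |  |
| Tuesday's | 6.2 equiv | run made earlier |  |
| ochre | 1.50 equiv |  | 8.0 min |
| amber | 4.00 equiv |  | 8.0 min |
| violet | 2.50 equiv |  | 8.0 min |

| run | time / min | tris adduct / % | mono adduct / % |
|---|---|---|---|
| Wednesday's | 2.00 | 4.4 | 23.4 |
| Wednesday's | 4.00 | 18.2 | 32.9 |
| Wednesday's | 6.00 | 27.2 | 27.7 |
| Wednesday's | 8.00 | 35.5 | 22.7 |
| Tuesday's | 2.00 | 32.1 | 25.9 |
| Tuesday's | 4.00 | 78.8 | 10.2 |
| Tuesday's | 6.00 | 91.6 | 3.2 |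
| Tuesday's | 8.00 | 95.1 | 1.5 |

(each reading ± 1 percentage point)

- as a solid, counted per litre of solution: solid substrate
- at the start none of the solid substrate is in solution

- which of these holds the largest part of the solid substrate at the end of ochre (solid substrate / double product / tris adduct / mono adduct)
- which of these holds the largest part of the solid substrate at the end of amber (solid substrate / double product / tris adduct / mono adduct)
- which of these holds the largest part of the solid substrate at the end of violet (solid substrate / double product / tris adduct / mono adduct)
- final tris adduct in amber, as a percentage of the solid substrate charged

Why compare flasks by partner? Each addition consumes partner, so with partner frozen at its mean every step is pseudo-first-order, and a flask with less partner passes through the same composition later.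

How much partner does a composition cost? Take Tuesday's run at 4.00 min. Mono adduct plus 3 times tris adduct gives 2.47 per charge of solid substrate. Double product is unread, so this is a floor, but it stands on both sides of the ratio.

And the mean level? It is the charge minus half of that: 4.97 for Tuesday's run, 2.77 for amber. The stretch, Tuesday's mean partner over another flask's at the same composition and the same substrate charge, is here 1.80.

Does it survive a test? Tuesday's reading at 2.00 min is 32.1% tris adduct, costing 1.22. The stretch places that composition in Wednesday's run at 7.51 min, and Wednesday's tris adduct passes that level between 6.00 min and 8.00 min.

The weak spot? The solid starts undissolved, and its dissolving need not stretch with partner, so I carry that as an open error.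

Your numbers? Ochre's charge of 1.50 equiv stands against that floor cost of 1.22, so the 12.6 min I reckon for that composition is an earliest time and no promise that ochre gets there; it is later than ochre's end, so I name mono adduct. Violet reaches it at 5.92 min, earlier, so I name tris adduct. Amber's end corresponds to Tuesday's 4.46 min, and interpolating gives 81.7%.

The forecast names mono adduct, tris adduct and tris adduct for ochre, amber and violet and puts amber at 73%, below my figure, on the ground “early progress is about 0.65 of Tuesday's pace”.

The largest part at the end is mono adduct in ochre, tris adduct in amber and tris adduct in violet, and amber's tris adduct is 79.1%.

    starting material + partner → mono adduct (k = 0.0130 M⁻¹ s⁻¹)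
    partner + mono adduct → double product (k = 0.0110 M⁻¹ s⁻¹)
    partner + double product → tris adduct (k = 0.0230 M⁻¹ s⁻¹)
    solid substrate ⇌ starting material, rate k4*(cs4 - [starting material]) while solid is left; crystals form when [starting material] > cs4 (solubility = 0.330 M, k = 0.0140 s⁻¹)
    mono adduct ⇌ isomer of the product (K = 0.620, k = 0.00200 s⁻¹)

Amber's 79.1% at 8.0 min stands beside Tuesday's 78.8% at 4.00 min, so the stretch read there is 2.00 against the reckoned 1.80, and my figure is 2.6 percentage points high. The neighbour charged with 0.16 M of solid substrate keeps amber's equivalents, so my reckoning, with partner counted per litre, gives a stretch behind amber equal to the charge ratio, 2.50, and puts amber's state at 4.00 min, tris adduct 49.6% with 49.6% of partner left, at 10.0 min. The neighbour shows tris adduct 48.6% with 50% of partner left already at 8.00 min, a stretch of 2.00 read there, so the reckoned stretch does not hold for it, and its isomer of the product stands at 12.6% against amber's 7.49%.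

The earlier runs and the new flask were computed for substances that don't exist; the scatter is artificial.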